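**Retrosynthetic overview**
1. Target 10 ⇒ (R)-diol 6 + linoleic acid 7. The ester C–O bond and the indole C3–C(stereocenter) bond are made together by an anodically triggered dehydroxylative 1,2-indolyl shift with carboxylate capture (inversion, R → S).
2. 6 ⇒ bromo diol 4 + prenylstannane 5 (Stille coupling at C6).
3. 4 ⇒ hydroxy ester 3 (double MeMgBr addition builds the CMe2OH unit).
4. 3 ⇒ 6-bromoindole 1 + methyl (R)-glycidate 2 (Friedel–Crafts epoxide opening; the only stereocenter comes from 2).
5. Rings: the indole is bought intact and no ring of the target is built; a transient spirocyclopropane is formed and opened in the last step.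

Assumption: the target stereocenter is (S) by CIP analysis of the given SMILES, and 1, 2 (the L-serine-derived enantiomer), 5 and 7 are taken as commercial.

**Step 1**
Reactants: 1 6-bromo-1H-indole; 2 methyl (2R)-oxirane-2-carboxylate
Product: 3 methyl (2R)-3-(6-bromo-1H-indol-3-yl)-2-hydroxypropanoate
Conditions: 1 (1.5 equiv), Sc(OTf)3 (10 mol%), CH2Cl2, 0 °C → rt
Reagents that add atoms: none
Why: Friedel–Crafts-type epoxide ring opening, in which Sc(OTf)3 chelated between the ester carbonyl and the epoxide oxygen directs indole C3 to the unsubstituted epoxide carbon, so the C2–O bond and the (R) stereocenter bought in 2 are untouched.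

**Step 2**
Reactants: 3 methyl (2R)-3-(6-bromo-1H-indol-3-yl)-2-hydroxypropanoate
Product: 4 (3R)-4-(6-bromo-1H-indol-3-yl)-2-methylbutane-2,3-diol
Conditions: MeMgBr (5 equiv), THF, 0 °C → rt; aq. NH4Cl
Reagents that add atoms: methylmagnesium bromide, C[Mg]Br
Why: Double Grignard addition to the ester after deprotonation of N–H and O–H gives the tertiary carbinol; the magnesium alkoxide at the carbinol carbon suppresses enolisation so the (R) configuration is kept, and the aryl bromide is inert to MeMgBr.

**Step 3**
Reactants: 4 (3R)-4-(6-bromo-1H-indol-3-yl)-2-methylbutane-2,3-diol; 5 tributyl(3-methylbut-2-en-1-yl)stannane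
Product: 6 (3R)-2-methyl-4-[6-(3-methylbut-2-en-1-yl)-1H-indol-3-yl]butane-2,3-diol
Conditions: 5 (1.3 equiv), Pd(PPh3)4 (5 mol%), DMF, 100 °C
Reagents that add atoms: none
Why: Stille cross-coupling, in which zerovalent palladium inserts into the C6–Br bond, the allylic stannane transmetalates and reductive elimination at the less hindered allyl terminus gives the linear prenyl arene; free N–H and hydroxyls are tolerated and the stereocenter is not involved.

**Step 4**
Reactants: 6 (3R)-2-methyl-4-[6-(3-methylbut-2-en-1-yl)-1H-indol-3-yl]butane-2,3-diol; 7 (9Z,12Z)-octadeca-9,12-dienoic acid (linoleic acid)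
Product: 10 (2S)-3-hydroxy-3-methyl-2-[6-(3-methylbut-2-en-1-yl)-1H-indol-3-yl]butyl (9Z,12Z)-octadeca-9,12-dienoate, via alkoxyphosphonium linoleate 8 (not isolated), via spirocyclopropane indoleninium linoleate 9 (not isolated)
Conditions: (4-MeOC6H4)3P (1.5 equiv), 7 (2.0 equiv), n-Bu4NBF4 (0.1 M), CH2Cl2/MeCN 4:1, 3 Å MS, undivided cell, graphite(+)/Pt(−), 0.5 mA cm−2, 2.5 F mol−1, 20 °C, Ar; then 40 °C, 1 h
Reagents that add atoms: none
Why: Proposed new method: anodic two-electron oxidation of the electron-rich triarylphosphine (more easily oxidised than the 3-alkylindole and far more easily than the alkenes) in the presence of the less hindered secondary hydroxyl gives alkoxyphosphonium 8 while the cathode reduces linoleic acid to linoleate and H2; indole C3 then expels the phosphine oxide intramolecularly with inversion (3-exo-tet neighbouring-group attack, faster than carboxylate attack at the neopentyl-like carbinol carbon) to give spirocyclopropane indoleninium 9, and linoleate opens 9 in an SN2 manner at the unhindered CH2 with rearomatisation, so the indole ends on the former carbinol carbon (R → S, stereospecific) and the ester on the primary carbon; the closest known reaction types are the anodic generation of alkoxyphosphonium ions for Mitsunobu-type dehydroxylative substitution and the aryl-assisted solvolysis of 2-(indol-3-yl)ethyl sulfonates through spiro[cyclopropane-1,3'-indolenine] intermediates.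

**Compound list**
1 | 6-bromo-1H-indole | Brc1ccc2cc[nH]c2c1 | starting material
2 | methyl (2R)-oxirane-2-carboxylate (methyl (R)-glycidate) | COC(=O)[C@H]1CO1 | starting material
3 | methyl (2R)-3-(6-bromo-1H-indol-3-yl)-2-hydroxypropanoate | COC(=O)[C@H](O)Cc1c[nH]c2cc(Br)ccc12 | intermediate
4 | (3R)-4-(6-bromo-1H-indol-3-yl)-2-methylbutane-2,3-diol | CC(C)(O)[C@H](O)Cc1c[nH]c2cc(Br)ccc12 | intermediate
5 | tributyl(3-methylbut-2-en-1-yl)stannane | CCCC[Sn](CCCC)(CCCC)CC=C(C)C | starting material
6 | (3R)-2-methyl-4-[6-(3-methylbut-2-en-1-yl)-1H-indol-3-yl]butane-2,3-diol | CC(C)(O)[C@H](O)Cc1c[nH]c2cc(CC=C(C)C)ccc12 | intermediate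
7 | (9Z,12Z)-octadeca-9,12-dienoic acid (linoleic acid) | CCCCC/C=C\C/C=C\CCCCCCCC(=O)O | starting material
8 | {[(2R)-3-hydroxy-3-methyl-1-[6-(3-methylbut-2-en-1-yl)-1H-indol-3-yl]butan-2-yl]oxy}tris(4-methoxyphenyl)phosphonium linoleate | COc1ccc(cc1)[P+](O[C@H](Cc1c[nH]c2cc(CC=C(C)C)ccc12)C(C)(C)O)(c1ccc(OC)cc1)c1ccc(OC)cc1.CCCCC/C=C\C/C=C\CCCCCCCC(=O)[O-] | intermediate
9 | (2R)-2-(2-hydroxypropan-2-yl)-6'-(3-methylbut-2-en-1-yl)spiro[cyclopropane-1,3'-indol]-1'-ium linoleate (either configuration at the spiro carbon; both open to the same product) | CC(C)(O)[C@@H]1CC12C=[NH+]c3cc(CC=C(C)C)ccc23.CCCCC/C=C\C/C=C\CCCCCCCC(=O)[O-] | intermediate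
10 | (2S)-3-hydroxy-3-methyl-2-[6-(3-methylbut-2-en-1-yl)-1H-indol-3-yl]butyl (9Z,12Z)-octadeca-9,12-dienoate (CNP0180241.1) | CCCCC/C=C\C/C=C\CCCCCCCC(=O)OC[C@H](c1c[nH]c2cc(CC=C(C)C)ccc12)C(C)(C)O | target

**Totals**
Total step count: 4. Longest linear sequence: 4 steps (1 or 2 → 3 → 4 → 6 → 10).

**Steps most likely to fail**

Step 1 (Lewis-acid epoxide opening). The risks are a sluggish reaction of the electron-poor epoxide and some attack at C2. The fallback sets out from 2 and 1 and comes back at 4, replacing steps 1 and 2. MeLi (2.1 equiv, THF, −78 °C) is added to 2, where ester addition outruns epoxide opening, to give 2-[(2R)-oxiran-2-yl]propan-2-ol F1. Separately 1 is deprotonated with MeMgBr (ether/toluene, 0 °C) to (6-bromo-1H-indol-1-yl)magnesium bromide F2. F2 (2.2 equiv) then opens F1 at its terminal carbon through indole C3 (classical indolyl-Grignard epoxide opening, rt → 40 °C), giving 4 with the stereocenter again untouched.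

Step 3 (Stille prenylation). The risks are the branched 1,1-dimethylallyl isomer and slow coupling on the unprotected diol. The fallback sets out from 4 and comes back at 6 with the polarity of the partners reversed. Miyaura borylation (B2pin2, Pd(dppf)Cl2, KOAc, dioxane, 90 °C) gives (3R)-2-methyl-4-[6-(4,4,5,5-tetramethyl-1,3,2-dioxaborolan-2-yl)-1H-indol-3-yl]butane-2,3-diol F3. Suzuki–Miyaura allylation of F3 with 1-bromo-3-methylbut-2-ene (Pd(PPh3)4, K2CO3, THF/H2O, 60 °C) couples at the unsubstituted allyl terminus and gives 6.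

Step 4 (the proposed anodic migratory esterification). The risks are:
- competing anodic oxidation of the indole;
- acyl transfer from an acyloxyphosphonium ion to the secondary hydroxyl, giving the unrearranged secondary ester;
- closure of the vicinal diol to the epoxide, which is a dead end and, if it reopened through the indole, would erode the ee;
- incomplete opening of 9.

The fallback sets out from 6 and comes back at 10 using only known reaction types. The secondary hydroxyl is sulfonylated selectively with methanesulfonic anhydride (2,6-lutidine, CH2Cl2, −30 °C; the anhydride is used so that no chloride can capture the intermediate) to give (2R)-3-hydroxy-3-methyl-1-[6-(3-methylbut-2-en-1-yl)-1H-indol-3-yl]butan-2-yl methanesulfonate F4. Buffered solvolysis (NaHCO3, acetone/H2O, 40 °C) proceeds with indole participation through the spirocyclopropane and water attack at CH2, as established for tryptophol sulfonates, and gives (2S)-3-methyl-2-[6-(3-methylbut-2-en-1-yl)-1H-indol-3-yl]butane-1,3-diol F5 with inversion. The primary hydroxyl of F5 is then esterified with 7 (EDC·HCl, cat. DMAP, CH2Cl2, 0 °C), leaving the tertiary hydroxyl and the indole N–H free, to give 10.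

**Further compounds**
F1 | step 1 | 2-[(2R)-oxiran-2-yl]propan-2-ol | CC(C)(O)[C@H]1CO1
F2 | step 1 | (6-bromo-1H-indol-1-yl)magnesium bromide | Br[Mg]n1ccc2ccc(Br)cc12
F3 | step 3 | (3R)-2-methyl-4-[6-(4,4,5,5-tetramethyl-1,3,2-dioxaborolan-2-yl)-1H-indol-3-yl]butane-2,3-diol | CC(C)(O)[C@H](O)Cc1c[nH]c2cc(B3OC(C)(C)C(C)(C)O3)ccc12
F4 | step 4 | (2R)-3-hydroxy-3-methyl-1-[6-(3-methylbut-2-en-1-yl)-1H-indol-3-yl]butan-2-yl methanesulfonate | CC(C)(O)[C@H](OS(C)(=O)=O)Cc1c[nH]c2cc(CC=C(C)C)ccc12
F5 | step 4 | (2S)-3-methyl-2-[6-(3-methylbut-2-en-1-yl)-1H-indol-3-yl]butane-1,3-diol | OC[C@H](c1c[nH]c2cc(CC=C(C)C)ccc12)C(C)(C)O
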